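## Analysis of the target

The target (23) is an 8,3'-neolignan. Ring A is a cross-conjugated cyclohexa-2,5-dienone: C1 carbonyl, C2 allyl, C3 H, C4 quaternary, C5 methoxy, C6 H. It is joined through C4–C8 to a short chain (C8 methine carrying a methyl group, C7 methylene) that ends in ring B, a 3,4-dimethoxyphenyl group. These atom labels are kept for all intermediates.

There are two stereocentres, (S)-C4 (bearing OMe, C3, C5 and C8) and (R)-C8. They are adjacent, but no ring connects them. The two ring arms at C4 differ only by H on C3 against OMe on C5, so an external reagent that attacks a planar C4 gets almost no guidance from C8, and both C4 epimers must be expected.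

The C5-OMe/C1=O vinylogous ester has to be formed with the methoxy group on the more hindered oxygen, next to the quaternary carbon. It is therefore best inherited from an anisole rather than made by O-methylation of a 1,3-dione.

The molecule is sensitive in three ways. The tertiary bis-allylic ether at C4 ionises under acid (dienone–phenol chemistry). The allyl double bond migrates into conjugation under base. A radical or carbanion at C7 can expel ring A as an aromatic phenoxyl or phenoxide by cleavage of C4–C8.

The feature that invites the strategy is the array O–C4–C8–C7. The oxygen on C4 is 1,3 to C7, so one bridging atom between this oxygen and C7 closes a five-membered ring that is spiro to ring A. The C5 methoxy group next to C4 imposes A(1,3) strain on C8 and so fixes the face on which that ring can close. A boron atom on C7 can serve as the bridge and can afterwards be exchanged for ring B.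

## Retrosynthetic reasoning

**C4–O–CH3 bond.** The methyl ether of 23 is cut back to the tertiary quinol 21. The C4–O bond is not broken in the forward O-methylation, so the configuration of 21 is carried into 23. The methyl group comes last because the C4 oxygen is needed earlier as part of a ring.

**C7–aryl bond.** Quinol 21 is cut between C7 and ring B, to the spirocyclic borinic ester 19 and aryl bromide 20. Cutting here, rather than between C4 and C8, keeps the difficult quaternary centre out of the C–C bond-forming event and makes the precursor of the dearomatisation smaller. The boron left on C7 has two roles: it is the handle for a B-alkyl Suzuki–Miyaura coupling, and it is the tether that sets C4. The forward reaction has to transfer a primary alkyl group from boron to palladium without creating a radical or carbanion at C7.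

**C4–O bond (key disconnection).** In 19 the ring O–B–C7–C8–C4 is opened at C4–O, which leads back to the phenol boronic acid 17. The forward step oxidises the phenol with a trivalent iodine reagent (through 18) and lets the boron-bound hydroxyl capture C4 from within. Because the nucleophile is tied to C7, the face of attack is decided by the conformation about C4–C8, and A(1,3) strain with the C5 methoxy group fixes that conformation. C4 is thus set by C8 rather than by a choice between CH3 and CH2Ar. The gain is the quaternary stereocentre, the dearomatised ring A with its methoxy group already in place on C5, and a boron handle on C7, all from a flat phenol.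

**Boronic acid and C2–allyl bond.** 17 comes from its pinacol ester 16 by ester exchange. The C2–allyl bond of 16 is cut by an aromatic Claisen transform to the allyl aryl ether 14. The allyl group therefore protects the phenol oxygen during the organolithium steps and then moves to carbon.

**C7–C8 bond and the C8 stereocentre.** 14 is cut between C7 and C8, to the secondary benzylic boronic ester 10 and a one-carbon carbenoid from 11 (Matteson homologation, retention at C8). 10 is cut between C8 and ring A, to aryl boronic ester 6 and the chiral carbenoid derived from carbamate 7 (lithiation–borylation). This places the only reagent-controlled stereocentre, C8, in a reaction class with a predictable and high level of control, and both homologations use the same boron atom that later does the key step.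

**Aryl–boron and O–allyl bonds.** 6 comes from bromide 3 by bromine–lithium exchange and trapping with borate 4. 3 comes from phenol 1 and allyl bromide 2.

## Alternatives that were turned down

**Alternative 1:** (the textbook route) Disconnection of C4–OMe with external methanol. The complete phenol A1, 2-allyl-4-[(2R)-1-(3,4-dimethoxyphenyl)propan-2-yl]-5-methoxyphenol, would be oxidised with PhI(OAc)2 in methanol to give 23 directly. It was turned down because methanol attacks a planar C4 whose two faces differ only by CH3 against CH2Ar on C8. With the C8–H bond held next to the C5 methoxy group, the larger CH2Ar group shields the very face that must be attacked, so the C4 epimer A2 should form in at least equal amount. The route is two steps shorter, but it does not set the harder stereocentre at all.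

**Alternative 2:** Disconnection of C4–C8 by 1,2-addition. The organolithium A4, [(2R)-1-(3,4-dimethoxyphenyl)propan-2-yl]lithium, would add to the C4 carbonyl of quinone A3, 2-allyl-5-methoxy-1,4-benzoquinone, to give 21, followed by O-methylation. It was turned down for three reasons. A secondary alkyllithium without a stabilising heteroatom holds its configuration only at very low temperature. The quinone is a good electron acceptor, so electron transfer would compete with addition and racemise C8. The addition has an open transition state that gives no reason for one face of the C4 carbonyl over the other. Both stereocentres would be in doubt.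

**Alternative 3:** (biomimetic) Disconnection of C4–C8 by cation–olefin union. The quinone monoketal A5, 2-allyl-4,4,5-trimethoxycyclohexa-2,5-dien-1-one, would be ionised with acid and attacked at C4 by C8 of (E)-methylisoeugenol A6, and the C7 cation would be reduced by a hydride donor. It was turned down for four reasons. The cation from A5 carries charge at C2 as well as C4, and bond formation at the allyl-bearing C2 is expected to compete. The C7 cation sits next to the C5 methoxy oxygen and should close onto it with loss of methyl, giving the hydrobenzofuranone A7, faster than it is reduced. The hydride donor would also reduce the starting cation. There is no element that fixes the absolute configuration.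

Key step: step 7

## Route

Remark: carbamate 7 is taken as a purchased reagent (it is otherwise made in one operation from ethanol and N,N-diisopropylcarbamoyl chloride); atom labels C1–C8 are those of the target.

Step 1
Reactants: 1 4-bromo-3-methoxyphenol; 2 allyl bromide (3-bromoprop-1-ene)
Product: 3 1-bromo-2-methoxy-4-(prop-2-en-1-yloxy)benzene
Conditions: K2CO3, acetone, reflux
Reagents that add atoms: allyl bromide (2), C=CCBr
Why: Williamson ether synthesis of the phenoxide with a primary allylic bromide; the allyl ether protects the phenol through the organolithium steps and is the source of the C2 allyl group in step 5.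

Step 2
Reactants: 3 1-bromo-2-methoxy-4-(prop-2-en-1-yloxy)benzene; 4 2-isopropoxy-4,4,5,5-tetramethyl-1,3,2-dioxaborolane
Product: 6 2-[2-methoxy-4-(prop-2-en-1-yloxy)phenyl]-4,4,5,5-tetramethyl-1,3,2-dioxaborolane, via aryllithium 5 (not isolated)
Conditions: n-BuLi, THF, −78 °C; then 4, −78 °C to rt
Reagents that add atoms: 2-isopropoxy-4,4,5,5-tetramethyl-1,3,2-dioxaborolane (4), CC(C)OB1OC(C)(C)C(C)(C)O1
Why: Bromine–lithium exchange at −78 °C is faster than any attack on the allyl ether, and aryllithium 5 is trapped at boron with loss of isopropoxide (borylation of an aryllithium); the future C4 of ring A becomes the boron-bearing carbon.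

Step 3
Reactants: 6 2-[2-methoxy-4-(prop-2-en-1-yloxy)phenyl]-4,4,5,5-tetramethyl-1,3,2-dioxaborolane; 7 ethyl N,N-diisopropylcarbamate
Product: 10 2-{(1S)-1-[2-methoxy-4-(prop-2-en-1-yloxy)phenyl]ethyl}-4,4,5,5-tetramethyl-1,3,2-dioxaborolane, via lithiated carbamate 8 (not isolated), via boronate complex 9 (not isolated)
Conditions: 7, s-BuLi, (+)-sparteine, Et2O, −78 °C; then 6, −78 °C to 35 °C
Reagents that add atoms: ethyl N,N-diisopropylcarbamate (7), CCOC(=O)N(C(C)C)C(C)C
Why: Lithiation–borylation (1,2-metallate rearrangement): s-BuLi/(+)-sparteine removes the pro-R hydrogen of 7 to give the configurationally stable (R)-carbenoid 8, which adds to boron of 6 with retention to give 9. The aryl group then migrates from boron to carbon anti to the carbamate leaving group, with inversion, which sets C8 as (S) in 10; this is the spatial arrangement that is (R) in 14 and in the target.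

Step 4
Reactants: 10 2-{(1S)-1-[2-methoxy-4-(prop-2-en-1-yloxy)phenyl]ethyl}-4,4,5,5-tetramethyl-1,3,2-dioxaborolane; 11 bromochloromethane
Product: 14 2-{(2R)-2-[2-methoxy-4-(prop-2-en-1-yloxy)phenyl]propyl}-4,4,5,5-tetramethyl-1,3,2-dioxaborolane, via chloromethyllithium 12 (not isolated), via boronate complex 13 (not isolated)
Conditions: BrCH2Cl, n-BuLi, THF, −78 °C to rt
Reagents that add atoms: bromochloromethane (11), ClCBr
Why: Matteson one-carbon homologation: chloromethyllithium 12, made in the flask by bromine–lithium exchange, adds to boron, and the secondary benzylic group migrates with retention and displaces chloride. C7 is inserted without touching C8; the descriptor changes from S to R only because C7 now outranks the methyl group.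

Step 5
Reactants: 14 2-{(2R)-2-[2-methoxy-4-(prop-2-en-1-yloxy)phenyl]propyl}-4,4,5,5-tetramethyl-1,3,2-dioxaborolane
Product: 16 5-methoxy-2-(prop-2-en-1-yl)-4-[(2R)-1-(4,4,5,5-tetramethyl-1,3,2-dioxaborolan-2-yl)propan-2-yl]phenol, via cyclohexadienone 15 (not isolated)
Conditions: N,N-diethylaniline, 190 °C
Reagents that add atoms: none
Why: Aromatic Claisen rearrangement ([3,3]) to the ortho carbon remote from the methoxy group (the other ortho position is flanked on both sides), then tautomerisation of dienone 15 to the phenol; the alkylboronic ester and the C8 stereocentre take no part.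

Step 6
Reactants: 16 5-methoxy-2-(prop-2-en-1-yl)-4-[(2R)-1-(4,4,5,5-tetramethyl-1,3,2-dioxaborolan-2-yl)propan-2-yl]phenol
Product: 17 {(2R)-2-[4-hydroxy-2-methoxy-5-(prop-2-en-1-yl)phenyl]propyl}boronic acid
Conditions: MeB(OH)2 (excess), 0.1 M HCl, acetone/H2O, rt; evaporation
Reagents that add atoms: water, O
Why: Acid-catalysed transesterification of the pinacol ester with an excess of methylboronic acid; the volatile methylboronic pinacol ester is removed by evaporation, which drives the exchange to the free boronic acid needed as oxygen donor in step 7.

Step 7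
Reactants: 17 {(2R)-2-[4-hydroxy-2-methoxy-5-(prop-2-en-1-yl)phenyl]propyl}boronic acid
Product: 19 (4R,5S)-2-hydroxy-6-methoxy-4-methyl-9-(prop-2-en-1-yl)-1-oxa-2-boraspiro[4.5]deca-6,9-dien-8-one, via aryloxyiodane 18 (not isolated)
Conditions: PhI(OAc)2, (CF3)2CHOH/CH2Cl2, 0 °C
Reagents that add atoms: none
Why: Proposed new method: ligand exchange of the phenol with PhI(OAc)2 gives the aryloxy-λ3-iodane 18, whose para carbon C4 becomes electrophilic as PhI departs; the boron-bound hydroxyl, held three atoms from C4 (C4–C8–C7–B–O), captures it and loses a proton, so the C4–O bond and the oxaborolane ring form together. The closest known reaction type is the trivalent-iodine-mediated dearomative spirolactonisation or spiroetherification of para-substituted phenols; a B–OH group as tethered oxygen nucleophile has precedent only in boronic-acid hemiester oxa-Michael additions, hence the label. The ring closes in the 5-exo-trig mode onto C4 of ring A and leaves a spiro centre. The new stereocentre C4 is controlled by C8 through A(1,3) strain: the C5 methoxy group lies in the ring plane, so in the closing transition state the C8–H bond, not the C8–CH3 bond, must eclipse it, which places C7 and its boron over one face only; with (R)-C8 the oxygen is delivered to the face that gives (S)-C4. The same conformation keeps the C8–H bond out of alignment with the ring π system, which should disfavour loss of that proton to a quinone methide. The step needs para over ortho capture and intramolecular over intermolecular capture; the five-membered tether, the non-nucleophilic fluoroalcohol and the absence of any oxygen nucleophile other than acetate should secure both. The neutral boronic acid is chosen over a borate so that the C7–B bond is a poor σ-donor and closure through carbon to a spirocyclopropane does not compete; ring B is not yet present, so no second electron-rich arene can intercept the oxidant.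

Step 8
Reactants: 19 (4R,5S)-2-hydroxy-6-methoxy-4-methyl-9-(prop-2-en-1-yl)-1-oxa-2-boraspiro[4.5]deca-6,9-dien-8-one; 20 4-bromo-1,2-dimethoxybenzene
Product: 21 (4S)-4-[(2R)-1-(3,4-dimethoxyphenyl)propan-2-yl]-4-hydroxy-5-methoxy-2-(prop-2-en-1-yl)cyclohexa-2,5-dien-1-one
Conditions: Pd(OAc)2, RuPhos, K2CO3, toluene/H2O, 80 °C
Reagents that add atoms: 4-bromo-1,2-dimethoxybenzene (20), COc1ccc(Br)cc1OC
Why: B-alkyl Suzuki–Miyaura coupling: aqueous carbonate opens the cyclic borinic ester to a hydroxyboronate that transfers its primary alkyl group to the arylpalladium bromide; reductive elimination forms the C7–aryl bond, and hydrolysis of the remaining B–O bond frees the C4 hydroxyl. No radical or carbanion arises at C7, so the C4–C8 bond is not put at risk and neither stereocentre is touched.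

Step 9
Reactants: 21 (4S)-4-[(2R)-1-(3,4-dimethoxyphenyl)propan-2-yl]-4-hydroxy-5-methoxy-2-(prop-2-en-1-yl)cyclohexa-2,5-dien-1-one; 22 iodomethane
Product: 23 (4S)-4-[(2R)-1-(3,4-dimethoxyphenyl)propan-2-yl]-4,5-dimethoxy-2-(prop-2-en-1-yl)cyclohexa-2,5-dien-1-one
Conditions: MeI, Ag2O, MeCN, 40 °C, dark
Reagents that add atoms: iodomethane (22), CI
Why: Purdie methylation of the tertiary bis-allylic alcohol under neutral conditions, which avoids base-induced migration of the allyl double bond and acid-induced ionisation at C4; the C4–O bond is not broken, so the configuration is retained.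

## Compound list

1 | 4-bromo-3-methoxyphenol | Oc1ccc(Br)c(OC)c1 | starting material
2 | allyl bromide (3-bromoprop-1-ene) | C=CCBr | starting material
3 | 1-bromo-2-methoxy-4-(prop-2-en-1-yloxy)benzene | C=CCOc1ccc(Br)c(OC)c1 | intermediate
4 | 2-isopropoxy-4,4,5,5-tetramethyl-1,3,2-dioxaborolane | CC(C)OB1OC(C)(C)C(C)(C)O1 | starting material
5 | [2-methoxy-4-(prop-2-en-1-yloxy)phenyl]lithium (not isolated) | [Li]c1ccc(OCC=C)cc1OC | intermediate
6 | 2-[2-methoxy-4-(prop-2-en-1-yloxy)phenyl]-4,4,5,5-tetramethyl-1,3,2-dioxaborolane | C=CCOc1ccc(B2OC(C)(C)C(C)(C)O2)c(OC)c1 | intermediate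
7 | ethyl N,N-diisopropylcarbamate | CCOC(=O)N(C(C)C)C(C)C | starting material
8 | (1R)-1-lithioethyl N,N-diisopropylcarbamate, (+)-sparteine complex (not isolated) | C[C@@H]([Li])OC(=O)N(C(C)C)C(C)C | intermediate
9 | lithium [(1R)-1-(N,N-diisopropylcarbamoyloxy)ethyl][2-methoxy-4-(prop-2-en-1-yloxy)phenyl](pinacolato)borate (not isolated) | [Li+].C[C@H](OC(=O)N(C(C)C)C(C)C)[B-]1(c2ccc(OCC=C)cc2OC)OC(C)(C)C(C)(C)O1 | intermediate
10 | 2-{(1S)-1-[2-methoxy-4-(prop-2-en-1-yloxy)phenyl]ethyl}-4,4,5,5-tetramethyl-1,3,2-dioxaborolane | C[C@H](B1OC(C)(C)C(C)(C)O1)c1ccc(OCC=C)cc1OC | intermediate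
11 | bromochloromethane | ClCBr | starting material
12 | (chloromethyl)lithium (not isolated) | [Li]CCl | intermediate
13 | lithium (chloromethyl){(1S)-1-[2-methoxy-4-(prop-2-en-1-yloxy)phenyl]ethyl}(pinacolato)borate (not isolated) | [Li+].C[C@@H](c1ccc(OCC=C)cc1OC)[B-]1(CCl)OC(C)(C)C(C)(C)O1 | intermediate
14 | 2-{(2R)-2-[2-methoxy-4-(prop-2-en-1-yloxy)phenyl]propyl}-4,4,5,5-tetramethyl-1,3,2-dioxaborolane | C[C@H](CB1OC(C)(C)C(C)(C)O1)c1ccc(OCC=C)cc1OC | intermediate
15 | 3-methoxy-6-(prop-2-en-1-yl)-4-[(2R)-1-(4,4,5,5-tetramethyl-1,3,2-dioxaborolan-2-yl)propan-2-yl]cyclohexa-2,4-dien-1-one, both C6 epimers (not isolated) | O=C1C=C(OC)C([C@H](C)CB2OC(C)(C)C(C)(C)O2)=CC1CC=C | intermediate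
16 | 5-methoxy-2-(prop-2-en-1-yl)-4-[(2R)-1-(4,4,5,5-tetramethyl-1,3,2-dioxaborolan-2-yl)propan-2-yl]phenol | Oc1cc(OC)c([C@H](C)CB2OC(C)(C)C(C)(C)O2)cc1CC=C | intermediate
17 | {(2R)-2-[4-hydroxy-2-methoxy-5-(prop-2-en-1-yl)phenyl]propyl}boronic acid | Oc1cc(OC)c([C@H](C)CB(O)O)cc1CC=C | intermediate
18 | {(2R)-2-[4-{[acetoxy(phenyl)-λ3-iodanyl]oxy}-2-methoxy-5-(prop-2-en-1-yl)phenyl]propyl}boronic acid (not isolated) | CC(=O)OI(c1ccccc1)Oc1cc(OC)c([C@H](C)CB(O)O)cc1CC=C | intermediate
19 | (4R,5S)-2-hydroxy-6-methoxy-4-methyl-9-(prop-2-en-1-yl)-1-oxa-2-boraspiro[4.5]deca-6,9-dien-8-one | C=CCC1=C[C@]2(OB(O)C[C@H]2C)C(OC)=CC1=O | intermediate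
20 | 4-bromo-1,2-dimethoxybenzene | COc1ccc(Br)cc1OC | starting material
21 | (4S)-4-[(2R)-1-(3,4-dimethoxyphenyl)propan-2-yl]-4-hydroxy-5-methoxy-2-(prop-2-en-1-yl)cyclohexa-2,5-dien-1-one | C=CCC1=C[C@@](O)([C@H](C)Cc2ccc(OC)c(OC)c2)C(OC)=CC1=O | intermediate
22 | iodomethane | CI | starting material
23 | (4S)-4-[(2R)-1-(3,4-dimethoxyphenyl)propan-2-yl]-4,5-dimethoxy-2-(prop-2-en-1-yl)cyclohexa-2,5-dien-1-one | C=CCC1=C[C@@](OC)([C@H](C)Cc2ccc(OC)c(OC)c2)C(OC)=CC1=O | target

## Step count and least certain steps

Total step count: 9. Longest linear sequence: 9 steps (1 to 23); aryl bromide 20 enters in step 8.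

**Step 7 (key step, proposed new method).** The most likely failure is capture of the electrophilic C4 by acetate or by adventitious water instead of the weakly nucleophilic boron-bound hydroxyl, which would lose the facial control. Oxidative loss of the C–B bond, or loss of the C8 proton towards a quinone methide, are further possible failures. The fallback uses only known chemistry and gives up the relay. It sets out from 16. Suzuki–Miyaura coupling with 20 (Pd(OAc)2, RuPhos, K2CO3, toluene/H2O) should give 2-allyl-4-[(2R)-1-(3,4-dimethoxyphenyl)propan-2-yl]-5-methoxyphenol F1 (the same compound as A1). Oxidation of F1 with PhI(OAc)2 in methanol at 0 °C should give 23 together with its C4 epimer F2, which would be removed by chromatography. The fallback comes back to the route at 23.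

**Step 8.** Transmetalation of the hindered hydroxyboronate may be slow. That would leave time for β-hydride elimination from the alkylpalladium intermediate, for Heck arylation or palladium-hydride migration of the allyl double bond, and for base-induced decay of the dienone. The fallback reverses the polarity of the coupling and sets out from 19. Oxidation of the C–B bond with Me3NO in THF should give the diol (4R)-4-hydroxy-4-[(2R)-1-hydroxypropan-2-yl]-5-methoxy-2-(prop-2-en-1-yl)cyclohexa-2,5-dien-1-one F3. Selective iodination of the primary hydroxyl (I2, PPh3, imidazole) should give the iodide F4. Negishi coupling of F4 with an excess of bromo(3,4-dimethoxyphenyl)zinc F5 (made from 20 with magnesium and ZnBr2), using Pd2(dba)3, tricyclopentylphosphine and N-methylimidazole in THF/NMP, comes back to the route at 21.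

**Step 5.** Part of the material may rearrange to the crowded ortho carbon between the oxygen and the methoxy group, and the long heating may cost material through deborylation. The fallback forms the C2–allyl bond by cross-coupling instead of a sigmatropic shift and sets out from 14. Removal of the O-allyl group with Pd(PPh3)4 and morpholine should give 3-methoxy-4-[(2R)-1-(4,4,5,5-tetramethyl-1,3,2-dioxaborolan-2-yl)propan-2-yl]phenol F6. Bromination with NBS in MeCN at 0 °C, at the ortho position para to the methoxy group, should give the bromophenol F7. Stille coupling of F7 with allyltributylstannane (Pd(PPh3)4, toluene, 100 °C), under which the alkylboronic ester is inert, comes back to the route at 16.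

**Step 6.** The ester exchange may stop short of completion, and the free alkylboronic acid may be lost by air oxidation or obscured by anhydride formation. The fallback goes through a crystalline salt and sets out from 16. KHF2 in aqueous methanol should give potassium trifluoro{(2R)-2-[4-hydroxy-2-methoxy-5-(prop-2-en-1-yl)phenyl]propyl}borate F8, which can be purified by crystallisation. Hydrolysis of F8 with Me3SiCl and water in MeCN, just before use, comes back to the route at 17.

## Further compounds

F1 | step 7 | 2-allyl-4-[(2R)-1-(3,4-dimethoxyphenyl)propan-2-yl]-5-methoxyphenol | Oc1cc(OC)c([C@H](C)Cc2ccc(OC)c(OC)c2)cc1CC=C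
F2 | step 7 | (4R)-4-[(2R)-1-(3,4-dimethoxyphenyl)propan-2-yl]-4,5-dimethoxy-2-(prop-2-en-1-yl)cyclohexa-2,5-dien-1-one (C4 epimer of 23) | C=CCC1=C[C@](OC)([C@H](C)Cc2ccc(OC)c(OC)c2)C(OC)=CC1=O
F3 | step 8 | (4R)-4-hydroxy-4-[(2R)-1-hydroxypropan-2-yl]-5-methoxy-2-(prop-2-en-1-yl)cyclohexa-2,5-dien-1-one | C=CCC1=C[C@@](O)([C@H](C)CO)C(OC)=CC1=O
F4 | step 8 | (4R)-4-hydroxy-4-[(2S)-1-iodopropan-2-yl]-5-methoxy-2-(prop-2-en-1-yl)cyclohexa-2,5-dien-1-one | C=CCC1=C[C@@](O)([C@H](C)CI)C(OC)=CC1=O
F5 | step 8 | bromo(3,4-dimethoxyphenyl)zinc | COc1ccc([Zn]Br)cc1OC
F6 | step 5 | 3-methoxy-4-[(2R)-1-(4,4,5,5-tetramethyl-1,3,2-dioxaborolan-2-yl)propan-2-yl]phenol | Oc1ccc([C@H](C)CB2OC(C)(C)C(C)(C)O2)c(OC)c1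
F7 | step 5 | 2-bromo-5-methoxy-4-[(2R)-1-(4,4,5,5-tetramethyl-1,3,2-dioxaborolan-2-yl)propan-2-yl]phenol | Oc1cc(OC)c([C@H](C)CB2OC(C)(C)C(C)(C)O2)cc1Br
F8 | step 6 | potassium trifluoro{(2R)-2-[4-hydroxy-2-methoxy-5-(prop-2-en-1-yl)phenyl]propyl}borate | [K+].Oc1cc(OC)c([C@H](C)C[B-](F)(F)F)cc1CC=C
A1 | alternative 1 | 2-allyl-4-[(2R)-1-(3,4-dimethoxyphenyl)propan-2-yl]-5-methoxyphenol | Oc1cc(OC)c([C@H](C)Cc2ccc(OC)c(OC)c2)cc1CC=C
A2 | alternative 1 | (4R)-4-[(2R)-1-(3,4-dimethoxyphenyl)propan-2-yl]-4,5-dimethoxy-2-(prop-2-en-1-yl)cyclohexa-2,5-dien-1-one (C4 epimer of 23) | C=CCC1=C[C@](OC)([C@H](C)Cc2ccc(OC)c(OC)c2)C(OC)=CC1=O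
A3 | alternative 2 | 2-allyl-5-methoxycyclohexa-2,5-diene-1,4-dione | C=CCC1=CC(=O)C(OC)=CC1=O
A4 | alternative 2 | [(2R)-1-(3,4-dimethoxyphenyl)propan-2-yl]lithium | [Li][C@H](C)Cc1ccc(OC)c(OC)c1
A5 | alternative 3 | 2-allyl-4,4,5-trimethoxycyclohexa-2,5-dien-1-one | C=CCC1=CC(OC)(OC)C(OC)=CC1=O
A6 | alternative 3 | (E)-1,2-dimethoxy-4-(prop-1-en-1-yl)benzene ((E)-methylisoeugenol) | C/C=C/c1ccc(OC)c(OC)c1
A7 | alternative 3 | 5-allyl-2-(3,4-dimethoxyphenyl)-3a-methoxy-3-methyl-3,3a-dihydro-1-benzofuran-6(2H)-one (racemic, configuration not controlled) | C=CCC1=CC2(OC)C(C)C(c3ccc(OC)c(OC)c3)OC2=CC1=O
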